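**The trap.** A plateau of target looks like an amount that simply scales with the charge, but a plateau can also be target being lost while it is made.

| flask | starting material | partner | base | remark | time |
|---|---|---|---|---|---|
| west | 0.25 M | 1 equiv | 0.020 equiv | run made earlier |  |
| larch | 0.25 M | 0.700 equiv | 0.0200 equiv |  | 30 min |
| birch | 0.50 M | 0.700 equiv | 0.0200 equiv |  | 30 min |
| cedar | 1.0 M | 0.700 equiv | 0.0200 equiv |  | 30 min |
| maple | 2.0 M | 0.700 equiv | 0.0200 equiv |  | 30 min |

west run (percent of the starting material charged)

| time / min | target / % | starting material / % |
|---|---|---|
| 0.833 | 1.1 | 98.7 |
| 1.33 | 1.6 | 98.4 |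
| 2.50 | 2.7 | 96.9 |
| 4.00 | 4.0 | 95.9 |
| 6.00 | 3.7 | 94.9 |
| 10.0 | 4.8 | 93.4 |

(scatter of a reading: 0.3 percentage points)

- "hardly changes" means that all values lie within two and a half points (for a concentration: within two and a half percent of the largest)
- no earlier run changes the charge of base; that part of a forecast is a guess

* [target] at the end for larch, birch, cedar, maple, in this order
* how that number moves from the first to the last of them (rises all the way / rises, then falls / falls all the way / hardly changes / falls, then rises)

**First instants.** In the west run, target reads 1.1 % after 0.833 min and 4.0 % after 4.00 min. At that point starting material and target still add up to 99.9 %, so target accounts for the starting material lost.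

**The middle.** Up to 10.0 min, target creeps to 4.8 %, but the sum drops by 1.7 percentage points. I suppose that starting material and target consume each other one to one, so target lost 0.85 points of that gap. Target stood near 4.17 % meanwhile, so I read 29.4 min as the target lifetime, the standing target divided by its rate of loss. With a scatter of 0.3 points on each reading, this is a rough value.

**The end.** This is a pseudo-first-order lifetime, so on my supposition it shortens in proportion to [starting material]. I assume making stops at 10.0 min and keep the west plateau share, which is a guess. The remaining 20.0 min is then 0.680 lifetimes for larch and 1.36 for birch. Each step along the row multiplies the charge by 2 and the lifetimes by 2, so with that share fixed the row falls from any flask counting above 0.693 lifetimes. Birch counts more, so my row stays nearly level to birch and then falls, from 0.00608 M for larch to 4.17 × 10⁻⁴ M for maple.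

**The forecast.** It gives 0.013 M, 0.04 M, 0.12 M and 0.35 M, a row that rises all the way, and says “All cases rise.” My reckoning differs from it in both numbers and shape.

**The result.** The flasks give 0.0103 M, 0.0149 M, 0.0109 M and 0.00176 M: the row rises, then falls, turning at 0.58 M.

    starting material + target → side product (k = 0.00190 M⁻¹ s⁻¹)
    base + by-product ⇌ salt, settled at all times (K = 2000 M⁻¹)
    target → over-reaction product (k = 8.70 × 10⁻⁶ s⁻¹)
    starting material + partner → target + by-product (k = 0.00130 M⁻¹ s⁻¹)
    2 partner → homo dimer (k = 0.0230 M⁻¹ s⁻¹)
    starting material + partner + by-product → target + 2 by-product (k = 0.0200 M⁻² s⁻¹)

**Maple counted.** Maple ends with 24.4 % side product, each unit counted as two. At 15.0 min, partner in maple stands at 0.00732 % and target at 1.18 %. The lifetime read in the west run, scaled to the starting material standing in maple then, gives the rough value 4.80 min. On that rough value the remaining 15.0 min is 3.12 lifetimes, which reckons target down to 0.0518 %. Maple reads 0.0881 % at 30.0 min.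

(All runs were generated by integration from invented constants; noise was put on by code.)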